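The cyclohexane (C5–C10, elemane numbering) is closed last, across C6–C7, by an intramolecular Nozaki–Hiyama allylation: the C13–C11=C7 allyl unit of a 3-(bromomethyl)butenolide adds to a C6 aldehyde. This one operation forms the carbocycle, sets C6 and C7, unveils the exocyclic methylene of the lactone ring and frees the C6 hydroxyl for the angelate; lactone and oxirane are already present. The precursor is an open chain in which the butenolide (C8) is joined through C9 (silyl ether) and the quaternary C10 (methyl, oxirane) to C5, which bears the aldehyde. C1, C10 and C5 come from an Evans aldol and a chelation-controlled dianionic Claisen rearrangement, C8 and C9 from a Brown anti-hydroxyallylation.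

Key step: step 16

Remark on the chemistry: the side-chain ester is read as the angelate, (2Z)-2-methylbut-2-enoate.

Atom labels: C1–C2 oxirane, C3=C4–C15 acrolein unit, C5–C10 carbocycle, C11–C13 methylene lactone, C14 methyl. Abbreviations: TBS = tert-butyldimethylsilyl, TES = triethylsilyl, PMB = 4-methoxybenzyl, Ipc = isopinocampheyl, pin = pinacolato; "TBSO" etc. denote the corresponding ethers.

Step 1
Reactants: 1 3-(TBSO)propanal
Product: 2 ethyl (2E)-5-(TBSO)pent-2-enoate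
Conditions: (EtO)2P(O)CH2CO2Et, NaH, THF, 0 °C to rt
Reagents that add atoms: triethyl phosphonoacetate, CCOC(=O)CP(=O)(OCC)OCC
Why: Horner–Wadsworth–Emmons olefination of an unhindered aldehyde with a stabilised phosphonate should give the E-enoate, whose geometry later fixes C5.

Step 2
Reactants: 2 ethyl (2E)-5-(TBSO)pent-2-enoate
Product: 3 (2E)-5-(TBSO)pent-2-en-1-ol
Conditions: i-Bu2AlH, CH2Cl2, −78 °C
Reagents that add atoms: none
Why: 1,2-reduction of the enoate with i-Bu2AlH should give the allylic alcohol with the E-alkene and the silyl ether untouched.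

Step 3
Reactants: 4 (4S)-4-benzyl-3-propanoyl-1,3-oxazolidin-2-one; 5 2-(PMBO)acetaldehyde
Product: 6 (4S)-4-benzyl-3-[(2S,3S)-3-hydroxy-2-methyl-4-(PMBO)butanoyl]-1,3-oxazolidin-2-one
Conditions: n-Bu2BOTf, i-Pr2NEt, CH2Cl2, −78 to 0 °C; then pH 7 buffer, MeOH, H2O2
Reagents that add atoms: none
Why: Evans syn-aldol reaction through the Z-boron enolate and a Zimmerman–Traxler transition state, in which the (S)-benzyl auxiliary shields one enolate face, should set the carbinol that becomes oxirane carbon C1 as S (the methyl-bearing centre is erased later as an enolate).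

Step 4
Reactants: 6 (4S)-4-benzyl-3-[(2S,3S)-3-hydroxy-2-methyl-4-(PMBO)butanoyl]-1,3-oxazolidin-2-one; 3 (2E)-5-(TBSO)pent-2-en-1-ol
Product: 7 (2E)-5-(TBSO)pent-2-en-1-yl (2S,3S)-3-hydroxy-2-methyl-4-(PMBO)butanoate
Conditions: 3 (2 equiv), MeMgBr, THF, 0 °C; then 6, 0 °C
Reagents that add atoms: none
Why: transesterification of the N-acyloxazolidinone by the bromomagnesium alkoxide of 3 should release the auxiliary and give the allyl ester without retro-aldol cleavage or change at the carbinol centre.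

Step 5
Reactants: 7 (2E)-5-(TBSO)pent-2-en-1-yl (2S,3S)-3-hydroxy-2-methyl-4-(PMBO)butanoate
Product: 9 (2R,3S)-3-hydroxy-2-methyl-4-(PMBO)-2-[(3R)-5-(TBSO)pent-1-en-3-yl]butanoic acid, via dilithium dianion 8 (not isolated)
Conditions: LiN(i-Pr)2 (2.4 equiv), THF, −78 to −20 °C, then 50 °C; aq. HCl work-up
Reagents that add atoms: none
Why: dianionic Ireland–Claisen rearrangement, in which the lithium chelate between alkoxide and enolate oxygens fixes the enolate geometry, the allyl terminus adds to C10 anti to the CH2OPMB group on the chelate ring as in a Fráter–Seebach alkylation, and the chair transition state with the E-alkene places the C4 chain cis to the methyl group, so that C10 and C5 are both set.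

Step 6
Reactants: 9 (2R,3S)-3-hydroxy-2-methyl-4-(PMBO)-2-[(3R)-5-(TBSO)pent-1-en-3-yl]butanoic acid
Product: 12 (3R,4S)-3-[(1S)-1-hydroxy-2-(PMBO)ethyl]-3-methyl-4-[2-(TBSO)ethyl]oxolan-2-one, via ozonide 10 (not isolated), via hydroxy acid 11 (not isolated)
Conditions: O3, CH2Cl2, −78 °C (Sudan red end point); then NaBH4, MeOH, −78 to 0 °C; aq. citric acid
Reagents that add atoms: ozone, [O-][O+]=O
Why: ozonolysis of the only alkene with reductive work-up should give the C6 primary alcohol, which lactonises onto the neighbouring acid (five-membered ring, gem-dialkyl effect) and so keeps C6 and C9 masked together and distinct from C15.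

Step 7
Reactants: 12 (3R,4S)-3-[(1S)-1-hydroxy-2-(PMBO)ethyl]-3-methyl-4-[2-(TBSO)ethyl]oxolan-2-one
Product: 13 (3R,4S)-3-[(1S)-1,2-dihydroxyethyl]-3-methyl-4-[2-(TBSO)ethyl]oxolan-2-one
Conditions: DDQ, CH2Cl2/pH 7 buffer, 0 °C to rt
Reagents that add atoms: none
Why: oxidative cleavage of the p-methoxybenzyl ether (electron transfer to DDQ, oxocarbenium ion, hydrolysis) should free the primary C2 hydroxyl while the silyl ether and the lactone stay intact.

Step 8
Reactants: 13 (3R,4S)-3-[(1S)-1,2-dihydroxyethyl]-3-methyl-4-[2-(TBSO)ethyl]oxolan-2-one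
Product: 14 (3R,4S)-3-methyl-3-[(2S)-oxiran-2-yl]-4-[2-(TBSO)ethyl]oxolan-2-one
Conditions: PPh3, DIAD, toluene, 80 °C
Reagents that add atoms: none
Why: Mitsunobu cyclodehydration of the terminal 1,2-diol activates the primary hydroxyl as its oxyphosphonium ion, which the C1 oxygen displaces, so the oxirane forms with retention at C1 (S).

Step 9
Reactants: 14 (3R,4S)-3-methyl-3-[(2S)-oxiran-2-yl]-4-[2-(TBSO)ethyl]oxolan-2-one
Product: 15 (3R,4S)-3-methyl-3-[(2S)-oxiran-2-yl]-4-[2-(TBSO)ethyl]oxolan-2-ol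
Conditions: i-Bu2AlH (1.1 equiv), CH2Cl2, −78 °C
Reagents that add atoms: none
Why: partial reduction of the hindered lactone should stop at the lactol (stable aluminium hemiacetal at −78 °C), a masked C9 aldehyde, with the oxirane untouched at this temperature.

Step 10
Reactants: 15 (3R,4S)-3-methyl-3-[(2S)-oxiran-2-yl]-4-[2-(TBSO)ethyl]oxolan-2-ol
Product: 17 (2S,3S,4S,5R)-3-methyl-3-[(2S)-oxiran-2-yl]-2-[2-(TBSO)ethyl]hept-6-ene-1,4,5-triol, via boron adduct 16 (not isolated)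
Conditions: allenyl-B(pin), (+)-Ipc2BH [from (−)-α-pinene], Et2O, 0 °C to rt; then 15, −78 °C to rt; then NaOH, H2O2, 0 °C
Reagents that add atoms: allenylboronic acid pinacol ester, C=C=CB1OC(C)(C)C(C)(C)O1; hydrogen peroxide, OO
Why: Brown anti-hydroxyallylation, in which the (E)-γ-borylallylborane made in the flask adds to the open hydroxy aldehyde through a chair Zimmerman–Traxler transition state, the E geometry giving the anti (erythro) C8/C9 relation, the isopinocampheyl groups from (−)-α-pinene directing attack to the re face of C9 (reagent control over the weak substrate bias), and the C8–B bond being oxidised with retention.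

Step 11
Reactants: 17 (2S,3S,4S,5R)-3-methyl-3-[(2S)-oxiran-2-yl]-2-[2-(TBSO)ethyl]hept-6-ene-1,4,5-triol
Product: 18 (3R,4S,5S,6S)-5-methyl-5-[(2S)-oxiran-2-yl]-6-[2-(TBSO)ethyl]-7-(TESO)hept-1-ene-3,4-diol
Conditions: Et3SiCl (1.05 equiv), imidazole, CH2Cl2, −40 °C
Reagents that add atoms: chlorotriethylsilane, CC[Si](Cl)(CC)CC
Why: silylation should be fastest at the unhindered primary C6 hydroxyl, so both secondary hydroxyls stay free.

Step 12
Reactants: 18 (3R,4S,5S,6S)-5-methyl-5-[(2S)-oxiran-2-yl]-6-[2-(TBSO)ethyl]-7-(TESO)hept-1-ene-3,4-diol; 19 2-(bromomethyl)prop-2-enoic acid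
Product: 20 (3R,4S,5S,6S)-4-hydroxy-5-methyl-5-[(2S)-oxiran-2-yl]-6-[2-(TBSO)ethyl]-7-(TESO)hept-1-en-3-yl 2-(bromomethyl)prop-2-enoate
Conditions: DIC, DMAP (cat.), CH2Cl2, −20 °C
Reagents that add atoms: none
Why: Steglich esterification should take place at the allylic C8 hydroxyl, because the C9 hydroxyl is flanked by the quaternary C10 and is far more hindered.

Step 13
Reactants: 20 (3R,4S,5S,6S)-4-hydroxy-5-methyl-5-[(2S)-oxiran-2-yl]-6-[2-(TBSO)ethyl]-7-(TESO)hept-1-en-3-yl 2-(bromomethyl)prop-2-enoate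
Product: 21 (5R)-3-(bromomethyl)-5-[(1S,2S,3S)-1-hydroxy-2-methyl-2-[(2S)-oxiran-2-yl]-3-[2-(TBSO)ethyl]-4-(TESO)butyl]furan-2(5H)-one
Conditions: second-generation Hoveyda–Grubbs catalyst (10 mol%), toluene, 80 °C
Reagents that add atoms: none
Why: ring-closing metathesis between the C7 vinyl group and the acrylate, the only two alkenes present, should close the butenolide and so deliver the 3-(bromomethyl)furanone without touching a stereocentre.

Step 14
Reactants: 21 (5R)-3-(bromomethyl)-5-[(1S,2S,3S)-1-hydroxy-2-methyl-2-[(2S)-oxiran-2-yl]-3-[2-(TBSO)ethyl]-4-(TESO)butyl]furan-2(5H)-one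
Product: 22 (5R)-3-(bromomethyl)-5-[(1S,2R,3S)-2-methyl-2-[(2S)-oxiran-2-yl]-3-[2-(TBSO)ethyl]-1,4-bis(TESO)butyl]furan-2(5H)-one
Conditions: Et3SiOTf, 2,6-lutidine, CH2Cl2, −78 °C
Reagents that add atoms: triethylsilyl trifluoromethanesulfonate, CC[Si](CC)(CC)OS(=O)(=O)C(F)(F)F
Why: the silyl triflate should silylate the hindered C9 hydroxyl, which keeps it out of the later acylation and places a bulky group that must sit equatorial in the cyclisation.

Step 15
Reactants: 22 (5R)-3-(bromomethyl)-5-[(1S,2R,3S)-2-methyl-2-[(2S)-oxiran-2-yl]-3-[2-(TBSO)ethyl]-1,4-bis(TESO)butyl]furan-2(5H)-one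
Product: 24 (2S,3R,4S)-4-[(2R)-4-(bromomethyl)-5-oxo-2,5-dihydrofuran-2-yl]-3-methyl-3-[(2S)-oxiran-2-yl]-2-[2-(TBSO)ethyl]-4-(TESO)butanal, via primary alcohol 23 (not isolated)
Conditions: (COCl)2, DMSO, CH2Cl2, −78 to −30 °C; then Et3N, −78 °C
Reagents that add atoms: none
Why: Swern oxidation applied directly to the primary triethylsilyl ether, which the chlorosulfonium reagent cleaves and oxidises in one flask while the secondary triethylsilyl and the tert-butyldimethylsilyl ethers survive, should give the aldehyde, the low temperature keeping C5 from epimerising.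

Step 16
Reactants: 24 (2S,3R,4S)-4-[(2R)-4-(bromomethyl)-5-oxo-2,5-dihydrofuran-2-yl]-3-methyl-3-[(2S)-oxiran-2-yl]-2-[2-(TBSO)ethyl]-4-(TESO)butanal
Product: 26 (3aR,4S,5S,6R,7S,7aR)-4-hydroxy-6-methyl-3-methylidene-6-[(2S)-oxiran-2-yl]-5-[2-(TBSO)ethyl]-7-(TESO)hexahydro-1-benzofuran-2(3H)-one, via allylchromium species 25 (not isolated)
Conditions: CrCl2 (5 equiv), THF, rt, high dilution
Reagents that add atoms: none
Why: Two CrCl2 reduce the allylic C13–Br bond to a trivalent allylchromium species, which adds through its γ-carbon C7 to the C6 aldehyde in a chair Zimmerman–Traxler transition state (intramolecular Nozaki–Hiyama allylation; closest known reaction type: chromium-, zinc- or tin-mediated Barbier additions of 3-(halomethyl)furan-2(5H)-ones and 2-(halomethyl)acrylates to aldehydes). The cyclohexane closes in the 6-exo mode at C6–C7, and the C11=C13 methylene appears exocyclic to the lactone at the same time. C7 is controlled by the C8 stereocentre, because the four-atom tether can reach only the butenolide face that carries C9, so the lactone ends cis-fused. C6 is controlled by the closed transition state, in which C8 is the E-substituent of the allyl unit and the aldehyde substituent C5 sits equatorial, which puts O6 trans to C11 (6S). The step needs this anti selectivity and tolerance of the oxirane; the first is secured by the chair that keeps the bulky C9 silyl ether equatorial (the competing chair forces it syn-axial to C11), the second by the mild, non-basic divalent chromium.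

Step 17
Reactants: 26 (3aR,4S,5S,6R,7S,7aR)-4-hydroxy-6-methyl-3-methylidene-6-[(2S)-oxiran-2-yl]-5-[2-(TBSO)ethyl]-7-(TESO)hexahydro-1-benzofuran-2(3H)-one; 27 (2Z)-2-methylbut-2-enoic acid
Product: 28 (3aR,4S,5S,6R,7S,7aR)-6-methyl-3-methylidene-6-[(2S)-oxiran-2-yl]-2-oxo-5-[2-(TBSO)ethyl]-7-(TESO)octahydro-1-benzofuran-4-yl (2Z)-2-methylbut-2-enoate
Conditions: 27, 2,4,6-Cl3C6H2COCl, Et3N, toluene, rt; then 26, DMAP, toluene, 40 °C
Reagents that add atoms: none
Why: Yamaguchi esterification through the preformed mixed anhydride should acylate the hindered C6 hydroxyl at oxygen (C6 unchanged) under conditions that keep the Z geometry of the angelate.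

Step 18
Reactants: 28 (3aR,4S,5S,6R,7S,7aR)-6-methyl-3-methylidene-6-[(2S)-oxiran-2-yl]-2-oxo-5-[2-(TBSO)ethyl]-7-(TESO)octahydro-1-benzofuran-4-yl (2Z)-2-methylbut-2-enoate
Product: 29 (3aR,4S,5S,6S,7S,7aR)-7-hydroxy-5-(2-hydroxyethyl)-6-methyl-3-methylidene-6-[(2S)-oxiran-2-yl]-2-oxooctahydro-1-benzofuran-4-yl (2Z)-2-methylbut-2-enoate
Conditions: HF·pyridine, pyridine, THF, 0 °C to rt
Reagents that add atoms: none
Why: buffered fluoride should cleave both silyl ethers (strong Si–F bond) without opening the oxirane or touching the two unsaturated esters.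

Step 19
Reactants: 29 (3aR,4S,5S,6S,7S,7aR)-7-hydroxy-5-(2-hydroxyethyl)-6-methyl-3-methylidene-6-[(2S)-oxiran-2-yl]-2-oxooctahydro-1-benzofuran-4-yl (2Z)-2-methylbut-2-enoate
Product: 30 (3aR,4S,5S,6S,7S,7aR)-7-hydroxy-6-methyl-3-methylidene-6-[(2S)-oxiran-2-yl]-2-oxo-5-(2-oxoethyl)octahydro-1-benzofuran-4-yl (2Z)-2-methylbut-2-enoate
Conditions: TEMPO (cat.), PhI(OAc)2, CH2Cl2, rt
Reagents that add atoms: none
Why: oxoammonium (TEMPO) oxidation is selective for the primary C15 alcohol over the hindered secondary C9 alcohol and should stop at the aldehyde.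

Step 20
Reactants: 30 (3aR,4S,5S,6S,7S,7aR)-7-hydroxy-6-methyl-3-methylidene-6-[(2S)-oxiran-2-yl]-2-oxo-5-(2-oxoethyl)octahydro-1-benzofuran-4-yl (2Z)-2-methylbut-2-enoate
Product: 31 (3aR,4S,5R,6S,7S,7aR)-7-hydroxy-6-methyl-3-methylidene-6-[(2S)-oxiran-2-yl]-2-oxo-5-(3-oxoprop-1-en-2-yl)octahydro-1-benzofuran-4-yl (2Z)-2-methylbut-2-enoate
Conditions: CH2O (37% aq.), pyrrolidine (10 mol%), EtCO2H (10 mol%), i-PrOH, 45 °C
Reagents that add atoms: formaldehyde, C=O
Why: amine-catalysed α-methylenation (Mannich condensation of the enamine with formaldehyde, then elimination) works only at the unbranched C15 aldehyde and should install C3, completing the acrolein unit without touching a stereocentre.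

Compound list

1 | 3-(TBSO)propanal | O=CCCO[Si](C)(C)C(C)(C)C | starting material
2 | ethyl (2E)-5-(TBSO)pent-2-enoate | CCOC(=O)/C=C/CCO[Si](C)(C)C(C)(C)C | intermediate
3 | (2E)-5-(TBSO)pent-2-en-1-ol | OC/C=C/CCO[Si](C)(C)C(C)(C)C | intermediate
4 | (4S)-4-benzyl-3-propanoyl-1,3-oxazolidin-2-one | CCC(=O)N1[C@@H](Cc2ccccc2)COC1=O | starting material
5 | 2-(PMBO)acetaldehyde | O=CCOCc1ccc(OC)cc1 | starting material
6 | (4S)-4-benzyl-3-[(2S,3S)-3-hydroxy-2-methyl-4-(PMBO)butanoyl]-1,3-oxazolidin-2-one | O=C(N1[C@@H](Cc2ccccc2)COC1=O)[C@@H](C)[C@H](O)COCc1ccc(OC)cc1 | intermediate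
7 | (2E)-5-(TBSO)pent-2-en-1-yl (2S,3S)-3-hydroxy-2-methyl-4-(PMBO)butanoate | O=C(OC/C=C/CCO[Si](C)(C)C(C)(C)C)[C@@H](C)[C@H](O)COCc1ccc(OC)cc1 | intermediate
8 | dilithium alkoxide-enolate of 7 (chelated; carbinol carbon cis to the enolate oxygen) | [Li+].[Li+].[O-]/C(OC/C=C/CCO[Si](C)(C)C(C)(C)C)=C(/C)[C@H]([O-])COCc1ccc(OC)cc1 | intermediate
9 | (2R,3S)-3-hydroxy-2-methyl-4-(PMBO)-2-[(3R)-5-(TBSO)pent-1-en-3-yl]butanoic acid | C=C[C@@H](CCO[Si](C)(C)C(C)(C)C)[C@](C)([C@H](O)COCc1ccc(OC)cc1)C(=O)O | intermediate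
10 | secondary ozonide (1,2,4-trioxolane) at the former vinyl group of 9 | C1OC(OO1)[C@@H](CCO[Si](C)(C)C(C)(C)C)[C@](C)([C@H](O)COCc1ccc(OC)cc1)C(=O)O | intermediate
11 | (2R,3S)-3-hydroxy-2-[(2S)-1-hydroxy-4-(TBSO)butan-2-yl]-2-methyl-4-(PMBO)butanoic acid | OC[C@@H](CCO[Si](C)(C)C(C)(C)C)[C@](C)([C@H](O)COCc1ccc(OC)cc1)C(=O)O | intermediate
12 | (3R,4S)-3-[(1S)-1-hydroxy-2-(PMBO)ethyl]-3-methyl-4-[2-(TBSO)ethyl]oxolan-2-one | O=C1OC[C@@H](CCO[Si](C)(C)C(C)(C)C)[C@]1(C)[C@H](O)COCc1ccc(OC)cc1 | intermediate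
13 | (3R,4S)-3-[(1S)-1,2-dihydroxyethyl]-3-methyl-4-[2-(TBSO)ethyl]oxolan-2-one | O=C1OC[C@@H](CCO[Si](C)(C)C(C)(C)C)[C@]1(C)[C@H](O)CO | intermediate
14 | (3R,4S)-3-methyl-3-[(2S)-oxiran-2-yl]-4-[2-(TBSO)ethyl]oxolan-2-one | O=C1OC[C@@H](CCO[Si](C)(C)C(C)(C)C)[C@]1(C)[C@H]1CO1 | intermediate
15 | (3R,4S)-3-methyl-3-[(2S)-oxiran-2-yl]-4-[2-(TBSO)ethyl]oxolan-2-ol (lactol, both anomers) | OC1OC[C@@H](CCO[Si](C)(C)C(C)(C)C)[C@]1(C)[C@H]1CO1 | intermediate
16 | allylboration adduct: C9 O-B(Ipc)2 borinate, C8 pinacol boronate, configuration as in 17 | C=C[C@@H](B1OC(C)(C)C(C)(C)O1)[C@@H](OB([C@H]2C[C@H]3C[C@@H]([C@@H]2C)C3(C)C)[C@H]2C[C@H]3C[C@@H]([C@@H]2C)C3(C)C)[C@@](C)([C@H]1CO1)[C@H](CCO[Si](C)(C)C(C)(C)C)CO | intermediate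
17 | (2S,3S,4S,5R)-3-methyl-3-[(2S)-oxiran-2-yl]-2-[2-(TBSO)ethyl]hept-6-ene-1,4,5-triol | C=C[C@@H](O)[C@@H](O)[C@@](C)([C@H]1CO1)[C@H](CCO[Si](C)(C)C(C)(C)C)CO | intermediate
18 | (3R,4S,5S,6S)-5-methyl-5-[(2S)-oxiran-2-yl]-6-[2-(TBSO)ethyl]-7-(TESO)hept-1-ene-3,4-diol | C=C[C@@H](O)[C@@H](O)[C@@](C)([C@H]1CO1)[C@H](CCO[Si](C)(C)C(C)(C)C)CO[Si](CC)(CC)CC | intermediate
19 | 2-(bromomethyl)prop-2-enoic acid | C=C(CBr)C(=O)O | starting material
20 | (3R,4S,5S,6S)-4-hydroxy-5-methyl-5-[(2S)-oxiran-2-yl]-6-[2-(TBSO)ethyl]-7-(TESO)hept-1-en-3-yl 2-(bromomethyl)prop-2-enoate | C=C[C@@H](OC(=O)C(=C)CBr)[C@@H](O)[C@@](C)([C@H]1CO1)[C@H](CCO[Si](C)(C)C(C)(C)C)CO[Si](CC)(CC)CC | intermediate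
21 | (5R)-3-(bromomethyl)-5-[(1S,2S,3S)-1-hydroxy-2-methyl-2-[(2S)-oxiran-2-yl]-3-[2-(TBSO)ethyl]-4-(TESO)butyl]furan-2(5H)-one | O=C1O[C@H](C=C1CBr)[C@@H](O)[C@@](C)([C@H]1CO1)[C@H](CCO[Si](C)(C)C(C)(C)C)CO[Si](CC)(CC)CC | intermediate
22 | (5R)-3-(bromomethyl)-5-[(1S,2R,3S)-2-methyl-2-[(2S)-oxiran-2-yl]-3-[2-(TBSO)ethyl]-1,4-bis(TESO)butyl]furan-2(5H)-one | O=C1O[C@H](C=C1CBr)[C@@H](O[Si](CC)(CC)CC)[C@@](C)([C@H]1CO1)[C@H](CCO[Si](C)(C)C(C)(C)C)CO[Si](CC)(CC)CC | intermediate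
23 | (5R)-3-(bromomethyl)-5-[(1S,2R,3S)-4-hydroxy-2-methyl-2-[(2S)-oxiran-2-yl]-3-[2-(TBSO)ethyl]-1-(TESO)butyl]furan-2(5H)-one | O=C1O[C@H](C=C1CBr)[C@@H](O[Si](CC)(CC)CC)[C@@](C)([C@H]1CO1)[C@H](CCO[Si](C)(C)C(C)(C)C)CO | intermediate
24 | (2S,3R,4S)-4-[(2R)-4-(bromomethyl)-5-oxo-2,5-dihydrofuran-2-yl]-3-methyl-3-[(2S)-oxiran-2-yl]-2-[2-(TBSO)ethyl]-4-(TESO)butanal | O=C1O[C@H](C=C1CBr)[C@@H](O[Si](CC)(CC)CC)[C@@](C)([C@H]1CO1)[C@H](CCO[Si](C)(C)C(C)(C)C)C=O | intermediate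
25 | allylchromium dichloride species of 24 (CrCl2 on C13 in place of Br) | O=C1O[C@H](C=C1C[Cr](Cl)Cl)[C@@H](O[Si](CC)(CC)CC)[C@@](C)([C@H]1CO1)[C@H](CCO[Si](C)(C)C(C)(C)C)C=O | intermediate
26 | (3aR,4S,5S,6R,7S,7aR)-4-hydroxy-6-methyl-3-methylidene-6-[(2S)-oxiran-2-yl]-5-[2-(TBSO)ethyl]-7-(TESO)hexahydro-1-benzofuran-2(3H)-one | C=C1C(=O)O[C@@H]2[C@H]1[C@@H](O)[C@@H](CCO[Si](C)(C)C(C)(C)C)[C@](C)([C@H]1CO1)[C@@H]2O[Si](CC)(CC)CC | intermediate
27 | (2Z)-2-methylbut-2-enoic acid (angelic acid) | C/C=C(/C)C(=O)O | starting material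
28 | (3aR,4S,5S,6R,7S,7aR)-6-methyl-3-methylidene-6-[(2S)-oxiran-2-yl]-2-oxo-5-[2-(TBSO)ethyl]-7-(TESO)octahydro-1-benzofuran-4-yl (2Z)-2-methylbut-2-enoate | C=C1C(=O)O[C@@H]2[C@H]1[C@@H](OC(=O)/C(C)=C\C)[C@@H](CCO[Si](C)(C)C(C)(C)C)[C@](C)([C@H]1CO1)[C@@H]2O[Si](CC)(CC)CC | intermediate
29 | (3aR,4S,5S,6S,7S,7aR)-7-hydroxy-5-(2-hydroxyethyl)-6-methyl-3-methylidene-6-[(2S)-oxiran-2-yl]-2-oxooctahydro-1-benzofuran-4-yl (2Z)-2-methylbut-2-enoate | C=C1C(=O)O[C@@H]2[C@H]1[C@@H](OC(=O)/C(C)=C\C)[C@@H](CCO)[C@](C)([C@H]1CO1)[C@@H]2O | intermediate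
30 | (3aR,4S,5S,6S,7S,7aR)-7-hydroxy-6-methyl-3-methylidene-6-[(2S)-oxiran-2-yl]-2-oxo-5-(2-oxoethyl)octahydro-1-benzofuran-4-yl (2Z)-2-methylbut-2-enoate | C=C1C(=O)O[C@@H]2[C@H]1[C@@H](OC(=O)/C(C)=C\C)[C@@H](CC=O)[C@](C)([C@H]1CO1)[C@@H]2O | intermediate
31 | (3aR,4S,5R,6S,7S,7aR)-7-hydroxy-6-methyl-3-methylidene-6-[(2S)-oxiran-2-yl]-2-oxo-5-(3-oxoprop-1-en-2-yl)octahydro-1-benzofuran-4-yl (2Z)-2-methylbut-2-enoate | C=C1C(=O)O[C@@H]2[C@H]1[C@@H](OC(=O)/C(C)=C\C)[C@@H](C(=C)C=O)[C@](C)([C@H]1CO1)[C@@H]2O | target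

Total step count: 20. Longest linear sequence: 19 steps (1 → 2 → 3 → 7 → 9 → 12 → 13 → 14 → 15 → 17 → 18 → 20 → 21 → 22 → 24 → 26 → 28 → 29 → 30 → 31).

Steps most likely to fail

Step 5. The fully substituted dianion 8 may undergo the sigmatropic shift too slowly, so that protonation or decomposition on warming lowers conversion and facial control at C10. Fallback, from 7 back to 9: the dianion is generated as before and silylated on both oxygens with Me3SiCl at −78 °C to give the bis(trimethylsilyl) ketene acetal F1, whose double-bond geometry is already fixed by the chelate. As a neutral Ireland–Claisen substrate F1 should rearrange at 60 °C to the trimethylsilyl ester F2. Mild aqueous acid removes both silyl groups and returns to acid 9.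

Step 10. The ring–chain equilibrium of lactol 15 lies on the closed side, so the allylboration may be slow and lose reagent control (facial selectivity at C9) on warming. Fallback, from 15 to 18: NaBH4 reduces 15 to the diol F3. Et3SiCl then silylates the less hindered primary C6 hydroxyl to give the mono-silyl ether F4. Dess–Martin periodinane oxidises the neopentyl C9 alcohol to the open-chain aldehyde F5. The same Brown reagent is then used on the free aldehyde at −78 °C, and oxidative work-up should give 18 directly.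

Step 16. Facial selectivity at C6 may erode (aldehyde substituent axial, or a boat transition state), the allylic bromide may be reduced without C–C bond formation, or the oxirane may be opened by the Lewis-acidic trivalent chromium salts. Fallback, from 22 to 26: palladium-catalysed borylation (B2pin2, Pd2(dba)3, DMSO, 50 °C) converts the allylic bromide into the allylboronate F6. The Swern protocol of step 15 then gives the boronate aldehyde F7. F7 should cyclise without any metal salt by intramolecular allylboration through the same closed chair, and hydrolysis of the borate gives 26.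

Further compounds

F1 | step 5 | bis(trimethylsilyl) ketene acetal / silyl ether of 7 (carbinol carbon cis to OSiMe3) | C[Si](C)(C)O/C(OC/C=C/CCO[Si](C)(C)C(C)(C)C)=C(/C)[C@H](O[Si](C)(C)C)COCc1ccc(OC)cc1
F2 | step 5 | trimethylsilyl (2R,3S)-2-methyl-4-(PMBO)-2-[(3R)-5-(TBSO)pent-1-en-3-yl]-3-(trimethylsilyloxy)butanoate | C=C[C@@H](CCO[Si](C)(C)C(C)(C)C)[C@](C)([C@H](O[Si](C)(C)C)COCc1ccc(OC)cc1)C(=O)O[Si](C)(C)C
F3 | step 10 | (2S,3S)-2-methyl-2-[(2S)-oxiran-2-yl]-3-[2-(TBSO)ethyl]butane-1,4-diol | OC[C@@H](CCO[Si](C)(C)C(C)(C)C)[C@](C)([C@H]1CO1)CO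
F4 | step 10 | (2S,3S)-2-methyl-2-[(2S)-oxiran-2-yl]-3-[2-(TBSO)ethyl]-4-(TESO)butan-1-ol | CC[Si](CC)(CC)OC[C@@H](CCO[Si](C)(C)C(C)(C)C)[C@](C)([C@H]1CO1)CO
F5 | step 10 | (2R,3S)-2-methyl-2-[(2S)-oxiran-2-yl]-3-[2-(TBSO)ethyl]-4-(TESO)butanal | CC[Si](CC)(CC)OC[C@@H](CCO[Si](C)(C)C(C)(C)C)[C@](C)([C@H]1CO1)C=O
F6 | step 16 | (5R)-5-[(1S,2R,3S)-2-methyl-2-[(2S)-oxiran-2-yl]-3-[2-(TBSO)ethyl]-1,4-bis(TESO)butyl]-3-[(pinacolatoboryl)methyl]furan-2(5H)-one | O=C1O[C@H](C=C1CB1OC(C)(C)C(C)(C)O1)[C@@H](O[Si](CC)(CC)CC)[C@@](C)([C@H]1CO1)[C@H](CCO[Si](C)(C)C(C)(C)C)CO[Si](CC)(CC)CC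
F7 | step 16 | (2S,3R,4S)-3-methyl-3-[(2S)-oxiran-2-yl]-4-[(2R)-5-oxo-4-[(pinacolatoboryl)methyl]-2,5-dihydrofuran-2-yl]-2-[2-(TBSO)ethyl]-4-(TESO)butanal | O=C1O[C@H](C=C1CB1OC(C)(C)C(C)(C)O1)[C@@H](O[Si](CC)(CC)CC)[C@@](C)([C@H]1CO1)[C@H](CCO[Si](C)(C)C(C)(C)C)C=O
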